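The constants of these flasks are not at hand, so two earlier runs at one enzyme charge must stand in for them, and the question is what a higher c(starting material) does to the c(target) reached at the end.

| flask | starting material | enzyme | remark | time |
|---|---|---|---|---|
| Tuesday's | 0.021 M | 44 µM | run made earlier |  |
| Saturday's | 0.12 M | 44 µM | run made earlier |  |
| north-west | 0.040 M | 44 µM |  | 5.0 min |
| north-east | 0.080 M | 44 µM |  | 5.0 min |
| south-west | 0.20 M | 44 µM |  | 5.0 min |

| Tuesday's: time / min | Tuesday's: target / % | Saturday's: time / min | Saturday's: target / % |
|---|---|---|---|
| 0.667 | 20 | 0.250 | 1 |
| 1.33 | 34 | 0.667 | 6 |
| 2.00 | 42 | 1.33 | 12 |
| 2.50 | 43 | 2.00 | 12 |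
| 3.00 | 46 | 2.50 | 19 |
| 4.00 | 50 | 4.00 | 16 |

(each reading ± 2 percentage points)

- "hardly changes" means that all values lie within two and a half points (for a concentration: within two and a half percent of the largest)

- [target] at the end for north-west, north-east, south-west, in this order
- how the row runs (falls all the way / rises all the way / falls, then rises / rises, then falls / hardly changes)

At 4.00 min Tuesday's run stands at 50% and Saturday's at 16%, so the percent fell by a factor of 3.12 while the charge rose by a factor of 5.71, which is less, and the amount made went up between these two charges. Ines and Marek agree on that and part on what lies beyond it. Ines holds that the enzyme has a ceiling, so that the percent can at worst fall as fast as the charge rises and the amount climbs towards that ceiling without coming down. Marek holds that the charge itself holds the enzyme back (substrate inhibition), and he takes the simplest form in which the percent can fall faster than the charge rises: the percent at a fixed time goes as a constant over one plus the square of the charge divided by K, which makes the amount peak where the charge equals K. Two runs cannot test this form; they only set its constants. Solved on the two readings, it gives 0.0783 M for the turning charge, the c(starting material) at which the percent falls just as fast as the charge rises, and this is a reading that carries the scatter of 2 percentage points. Marek's own reckoning for 4.00 min then gives 0.536 as the dilute fraction of the charge and 0.0170 M, 0.0210 M and 0.0142 M for north-west, north-east and south-west, with north-east on top; the asked time is 5.0 min, so he stands by the shape and not by the levels.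

Ines's forecast is 0.014 M, 0.017 M and 0.019 M, shape: rises all the way, and of the charge holding the enzyme back she says “nothing here demands it”.

The flasks give 0.0189 M, 0.0253 M and 0.0165 M, shape: rises, then falls. The row turns at 0.081 M, and below that charge, from north-west to north-east, Ines's climbing row holds.

    2 enzyme → spent catalyst (k = 108 L mol⁻¹ s⁻¹)
    starting material + enzyme → target + enzyme, rate k2*[starting material]*[enzyme]/(1 + ([starting material]/Km2) + ([starting material]/Ksi2)^2) (0.113 M, 0.0615 M, k = 216 L mol⁻¹ s⁻¹)
    target + enzyme ⇌ isomer of the product + enzyme, rate k3*[enzyme]*[target] forward; the back reaction follows from the equilibrium constant (K = 0.434, k = 165 L mol⁻¹ s⁻¹)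

Set into Marek's form, the turning charge makes the percent in north-west exceed that in south-west by a factor of 5.97, and the flasks hold 47.4% against 8.24%, a factor of 5.75. One part of the fall lies in the levelling-off with c(starting material) in the step to target: with that term taken away, the row changes shape and south-west ends at 0.0680 M instead of 0.0165 M, a factor of 4.13.

The readings were computed with constants of no real substance, noise included.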